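**Retrosynthetic overview**
- Target 19 comes from vinyl iodide 18 by Pd-catalysed reductive carbonylation, which adds the formyl carbon. 18 comes from boryl alcohol 13 by iododeboronation, isovalerylation at C3 and silyl-to-acetate exchange on the side chain.
- The strategy rests on the C2–C3 bond of the dihydrofuran ring. It joins the benzylic carbinol carbon C3 to C2, which carries the ring oxygen O1 and a 1,1-disubstituted alkene. This is the pattern left when the γ-carbon of a 2-substituted γ-aryloxyallyl metal adds to an aldehyde.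
- Key disconnection C2–C3: copper-catalysed enantioselective borylative cyclisation of the O-allenyl salicylaldehyde 10 with B2pin2. It closes the dihydrofuran ring (the only ring made; the benzene ring is bought) and sets C2 and C3 cis.
- 10 comes from 4-hydroxyacetophenone by ortho-formylation, O-propargylation, acetal masking of the aldehyde, Noyori transfer hydrogenation (side-chain S centre), silylation, propargyl-to-allenyl isomerisation and acetal hydrolysis.

Key step: step 8

Assumption: the sense of induction of the bisphosphine cannot be predicted with confidence for an O-allenyl substrate; both enantiomers of Ph-BPE are commercial, and the one that gives the (2R,3R)-cis diastereomer, as judged from the first trial, is used.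

**Step 1**
Reactants: 1 4-hydroxyacetophenone
Product: 3 5-acetyl-2-hydroxybenzaldehyde, via magnesium salicyl alkoxide 2 (not isolated)
Conditions: MgCl2, Et3N, paraformaldehyde, MeCN, reflux; 1 M HCl work-up
Reagents that add atoms: formaldehyde (as paraformaldehyde), C=O
Why: Casnati–Skattebøl ortho-formylation: the magnesium phenoxide delivers formaldehyde to the free position ortho to oxygen (para is blocked by the acetyl group), and the chelated salicyl alkoxide 2 is oxidised to the aldehyde by hydride transfer to a second formaldehyde.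

**Step 2**
Reactants: 3 5-acetyl-2-hydroxybenzaldehyde; 4 propargyl bromide
Product: 5 5-acetyl-2-(prop-2-yn-1-yloxy)benzaldehyde
Conditions: K2CO3, DMF, rt
Reagents that add atoms: none
Why: Williamson etherification; the phenoxide, the only acidic site, displaces bromide from the propargylic halide by SN2.

**Step 3**
Reactants: 5 5-acetyl-2-(prop-2-yn-1-yloxy)benzaldehyde
Product: 6 1-[3-(dimethoxymethyl)-4-(prop-2-yn-1-yloxy)phenyl]ethanone
Conditions: HC(OMe)3 (1.5 equiv), MeOH, PPTS (5 mol%), rt; Et3N quench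
Reagents that add atoms: trimethyl orthoformate, COC(OC)OC; methanol, CO
Why: Acid-catalysed acetalisation is far faster at the aryl aldehyde than at the para-alkoxy-deactivated aryl methyl ketone, so only the formyl group is masked, which keeps it out of the reduction in step 4 and away from the propargylic carbanion in step 6.

**Step 4**
Reactants: 6 1-[3-(dimethoxymethyl)-4-(prop-2-yn-1-yloxy)phenyl]ethanone
Product: 7 (1S)-1-[3-(dimethoxymethyl)-4-(prop-2-yn-1-yloxy)phenyl]ethanol
Conditions: RuCl[(S,S)-TsDPEN](p-cymene) (1 mol%), HCO2Na (5 equiv), H2O/MeOH 1:1, 40 °C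
Reagents that add atoms: none
Why: Noyori–Ikariya asymmetric transfer hydrogenation: the (S,S)-TsDPEN ruthenium hydride reduces the aryl methyl ketone through the six-membered CH/π-organised transition state that gives (S)-1-arylethanols, and the near-neutral formate medium leaves the acetal and the alkyne alone.

**Step 5**
Reactants: 7 (1S)-1-[3-(dimethoxymethyl)-4-(prop-2-yn-1-yloxy)phenyl]ethanol
Product: 8 tert-butyl{(1S)-1-[3-(dimethoxymethyl)-4-(prop-2-yn-1-yloxy)phenyl]ethoxy}dimethylsilane
Conditions: TBSCl, imidazole, DMF, rt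
Reagents that add atoms: tert-butyldimethylsilyl chloride, CC(C)(C)[Si](C)(C)Cl
Why: Standard imidazole-promoted silylation of the secondary benzylic alcohol; no bond to the stereocentre is broken.

**Step 6**
Reactants: 8 tert-butyl{(1S)-1-[3-(dimethoxymethyl)-4-(prop-2-yn-1-yloxy)phenyl]ethoxy}dimethylsilane
Product: 9 tert-butyl{(1S)-1-[3-(dimethoxymethyl)-4-(propa-1,2-dien-1-yloxy)phenyl]ethoxy}dimethylsilane
Conditions: KOtBu (0.3 equiv), THF, rt
Reagents that add atoms: none
Why: Base-catalysed propargyl-to-allenyl prototropic isomerisation, well known for aryl propargyl ethers; with the aldehyde masked the delocalised carbanion has no electrophile to attack, and the silyl ether and acetal are inert to alkoxide.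

**Step 7**
Reactants: 9 tert-butyl{(1S)-1-[3-(dimethoxymethyl)-4-(propa-1,2-dien-1-yloxy)phenyl]ethoxy}dimethylsilane
Product: 10 5-[(1S)-1-(tert-butyldimethylsilyloxy)ethyl]-2-(propa-1,2-dien-1-yloxy)benzaldehyde
Conditions: PPTS (10 mol%), acetone/H2O 10:1, 0 °C to rt; NaHCO3 quench
Reagents that add atoms: water, O
Why: Specific-acid acetal hydrolysis through an ortho-alkoxy-stabilised oxocarbenium ion should be much faster than protonation of the aryl allenyl ether or ionisation of the benzylic silyl ether under pyridinium catalysis.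

**Step 8**
Reactants: 10 5-[(1S)-1-(tert-butyldimethylsilyloxy)ethyl]-2-(propa-1,2-dien-1-yloxy)benzaldehyde; 11 bis(pinacolato)diboron
Product: 13 (2R,3R)-5-[(1S)-1-(tert-butyldimethylsilyloxy)ethyl]-2-[1-(4,4,5,5-tetramethyl-1,3,2-dioxaborolan-2-yl)ethenyl]-2,3-dihydro-1-benzofuran-3-ol, via O-boryl ether 12 (not isolated)
Conditions: CuCl (5 mol%), Ph-BPE (6 mol%, enantiomer chosen for the 2R,3R configuration of 13), NaOtBu (6 mol%), B2pin2 (1.2 equiv), THF, 0 °C to rt; pH 7 buffer work-up
Reagents that add atoms: none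
Why: Proposed new method: the monovalent copper boryl LCu–Bpin (from CuCl, NaOtBu, the bisphosphine and B2pin2) should add across the terminal C=C of the aryloxyallene on the face away from the aryloxy group, placing boron on the central carbon and giving a (Z)-2-boryl-γ-aryloxyallylcopper; this transfers its oxygen-bearing γ-carbon to the ortho aldehyde through a six-membered cyclic transition state, forming C2–C3, and the copper alkoxide is then borylated by B2pin2 to give 12 and return LCu–Bpin. The closest known reactions are the copper–bisphosphine-catalysed enantioselective borylative coupling of allenes with aldehydes and the borylative cyclisation of carbon-tethered allenyl ketones; the O-allenyl tether is the untested element. The dihydrofuran ring closes by 5-exo-trig attack of C2 on the carbonyl carbon while the double bond moves out to become the 1,1-disubstituted alkenyl boronate. C2 and C3 are set together: their cis relationship follows from the cis-fused bicyclic transition state imposed by the three-atom tether (C3a, C7a, O1) and from the (Z)-allylcopper geometry, and their absolute configuration from the chiral bisphosphine on copper, the side-chain S centre being too remote to interfere. The step needs borylcupration of the allene to outrun 1,2-addition of the copper boryl to the aldehyde and base-induced reaction of the allenyl ether, which the unhindered electron-rich terminal C=C and the restriction of alkoxide to the catalyst loading should secure.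

**Step 9**
Reactants: 13 (2R,3R)-5-[(1S)-1-(tert-butyldimethylsilyloxy)ethyl]-2-[1-(4,4,5,5-tetramethyl-1,3,2-dioxaborolan-2-yl)ethenyl]-2,3-dihydro-1-benzofuran-3-ol
Product: 14 (2S,3R)-5-[(1S)-1-(tert-butyldimethylsilyloxy)ethyl]-2-(1-iodoethenyl)-2,3-dihydro-1-benzofuran-3-ol
Conditions: NaOH (3 M aq, 3 equiv), I2 (1.5 equiv), THF, 0 °C; Na2S2O3 quench
Reagents that add atoms: iodine, II
Why: Brown-type iododeboronation: hydroxide forms the alkenylboronate ate complex, which iodine cleaves at the ipso carbon; the terminal methylene has no geometry to lose and C2 and C3 are untouched (C2 becomes S only because iodine raises the CIP rank of the alkenyl carbon; the 2,3-cis arrangement is unchanged).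

**Step 10**
Reactants: 14 (2S,3R)-5-[(1S)-1-(tert-butyldimethylsilyloxy)ethyl]-2-(1-iodoethenyl)-2,3-dihydro-1-benzofuran-3-ol; 15 isovaleryl chloride
Product: 16 (2S,3R)-5-[(1S)-1-(tert-butyldimethylsilyloxy)ethyl]-2-(1-iodoethenyl)-2,3-dihydro-1-benzofuran-3-yl 3-methylbutanoate
Conditions: pyridine, DMAP (10 mol%), CH2Cl2, 0 °C to rt
Reagents that add atoms: none
Why: DMAP-catalysed O-acylation of the secondary alcohol via the acylpyridinium ion; the C3–O bond is not broken, so configuration is retained.

**Step 11**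
Reactants: 16 (2S,3R)-5-[(1S)-1-(tert-butyldimethylsilyloxy)ethyl]-2-(1-iodoethenyl)-2,3-dihydro-1-benzofuran-3-yl 3-methylbutanoate
Product: 17 (2S,3R)-5-[(1S)-1-hydroxyethyl]-2-(1-iodoethenyl)-2,3-dihydro-1-benzofuran-3-yl 3-methylbutanoate
Conditions: TBAF (1.5 equiv), AcOH (1.5 equiv), THF, 0 °C to rt
Reagents that add atoms: none
Why: Fluoride-mediated desilylation driven by the strong Si–F bond; acetic acid buffering protects the C3 ester from alkoxide, and the C–O bond at the side-chain stereocentre is untouched.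

**Step 12**
Reactants: 17 (2S,3R)-5-[(1S)-1-hydroxyethyl]-2-(1-iodoethenyl)-2,3-dihydro-1-benzofuran-3-yl 3-methylbutanoate
Product: 18 (2S,3R)-5-[(1S)-1-acetoxyethyl]-2-(1-iodoethenyl)-2,3-dihydro-1-benzofuran-3-yl 3-methylbutanoate
Conditions: Ac2O, pyridine, DMAP (5 mol%), CH2Cl2, 0 °C
Reagents that add atoms: acetic anhydride, CC(=O)OC(C)=O
Why: DMAP-catalysed acetylation of the secondary benzylic alcohol under basic conditions, with retention because the C–O bond is not broken.

**Step 13**
Reactants: 18 (2S,3R)-5-[(1S)-1-acetoxyethyl]-2-(1-iodoethenyl)-2,3-dihydro-1-benzofuran-3-yl 3-methylbutanoate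
Product: 19 (2R,3R)-5-[(1S)-1-acetoxyethyl]-2-(3-oxoprop-1-en-2-yl)-2,3-dihydro-1-benzofuran-3-yl 3-methylbutanoate
Conditions: CO (1–3 atm), Pd(PPh3)4 (5 mol%), Bu3SnH (1.1 equiv, syringe pump), THF, 50 °C
Reagents that add atoms: carbon monoxide, [C-]#[O+]
Why: Baillargeon–Stille reductive carbonylation: oxidative addition of zerovalent palladium to the vinyl iodide, CO insertion to the acylpalladium, hydride transfer from tin and reductive elimination give the 2-substituted acrolein; slow stannane addition suppresses hydrodeiodination and conjugate reduction, and the esters and stereocentres are not involved.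

**Compound list**
1 | 4-hydroxyacetophenone | CC(=O)c1ccc(O)cc1 | starting material
2 | 1-[4-hydroxy-3-(hydroxymethyl)phenyl]ethanone (present as its magnesium salt) | CC(=O)c1ccc(O)c(CO)c1 | intermediate
3 | 5-acetyl-2-hydroxybenzaldehyde | CC(=O)c1ccc(O)c(C=O)c1 | intermediate
4 | propargyl bromide (3-bromoprop-1-yne) | C#CCBr | starting material
5 | 5-acetyl-2-(prop-2-yn-1-yloxy)benzaldehyde | CC(=O)c1ccc(OCC#C)c(C=O)c1 | intermediate
6 | 1-[3-(dimethoxymethyl)-4-(prop-2-yn-1-yloxy)phenyl]ethanone | CC(=O)c1ccc(OCC#C)c(C(OC)OC)c1 | intermediate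
7 | (1S)-1-[3-(dimethoxymethyl)-4-(prop-2-yn-1-yloxy)phenyl]ethanol | C[C@H](O)c1ccc(OCC#C)c(C(OC)OC)c1 | intermediate
8 | tert-butyl{(1S)-1-[3-(dimethoxymethyl)-4-(prop-2-yn-1-yloxy)phenyl]ethoxy}dimethylsilane | C[C@H](O[Si](C)(C)C(C)(C)C)c1ccc(OCC#C)c(C(OC)OC)c1 | intermediate
9 | tert-butyl{(1S)-1-[3-(dimethoxymethyl)-4-(propa-1,2-dien-1-yloxy)phenyl]ethoxy}dimethylsilane | C[C@H](O[Si](C)(C)C(C)(C)C)c1ccc(OC=C=C)c(C(OC)OC)c1 | intermediate
10 | 5-[(1S)-1-(tert-butyldimethylsilyloxy)ethyl]-2-(propa-1,2-dien-1-yloxy)benzaldehyde | C=C=COc1ccc([C@H](C)O[Si](C)(C)C(C)(C)C)cc1C=O | intermediate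
11 | bis(pinacolato)diboron | CC1(C)OB(OC1(C)C)B1OC(C)(C)C(C)(C)O1 | starting material
12 | 2-{[(2R,3R)-5-[(1S)-1-(tert-butyldimethylsilyloxy)ethyl]-2-[1-(4,4,5,5-tetramethyl-1,3,2-dioxaborolan-2-yl)ethenyl]-2,3-dihydro-1-benzofuran-3-yl]oxy}-4,4,5,5-tetramethyl-1,3,2-dioxaborolane | C=C(B1OC(C)(C)C(C)(C)O1)[C@H]2Oc3ccc([C@H](C)O[Si](C)(C)C(C)(C)C)cc3[C@H]2OB4OC(C)(C)C(C)(C)O4 | intermediate
13 | (2R,3R)-5-[(1S)-1-(tert-butyldimethylsilyloxy)ethyl]-2-[1-(4,4,5,5-tetramethyl-1,3,2-dioxaborolan-2-yl)ethenyl]-2,3-dihydro-1-benzofuran-3-ol (2,3-cis) | C=C(B1OC(C)(C)C(C)(C)O1)[C@H]2Oc3ccc([C@H](C)O[Si](C)(C)C(C)(C)C)cc3[C@H]2O | intermediate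
14 | (2S,3R)-5-[(1S)-1-(tert-butyldimethylsilyloxy)ethyl]-2-(1-iodoethenyl)-2,3-dihydro-1-benzofuran-3-ol (2,3-cis) | C=C(I)[C@H]1Oc2ccc([C@H](C)O[Si](C)(C)C(C)(C)C)cc2[C@H]1O | intermediate
15 | isovaleryl chloride (3-methylbutanoyl chloride) | CC(C)CC(=O)Cl | starting material
16 | (2S,3R)-5-[(1S)-1-(tert-butyldimethylsilyloxy)ethyl]-2-(1-iodoethenyl)-2,3-dihydro-1-benzofuran-3-yl 3-methylbutanoate | C=C(I)[C@H]1Oc2ccc([C@H](C)O[Si](C)(C)C(C)(C)C)cc2[C@H]1OC(=O)CC(C)C | intermediate
17 | (2S,3R)-5-[(1S)-1-hydroxyethyl]-2-(1-iodoethenyl)-2,3-dihydro-1-benzofuran-3-yl 3-methylbutanoate | C=C(I)[C@H]1Oc2ccc([C@H](C)O)cc2[C@H]1OC(=O)CC(C)C | intermediate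
18 | (2S,3R)-5-[(1S)-1-acetoxyethyl]-2-(1-iodoethenyl)-2,3-dihydro-1-benzofuran-3-yl 3-methylbutanoate | C=C(I)[C@H]1Oc2ccc([C@H](C)OC(C)=O)cc2[C@H]1OC(=O)CC(C)C | intermediate
19 | (2R,3R)-5-[(1S)-1-acetoxyethyl]-2-(3-oxoprop-1-en-2-yl)-2,3-dihydro-1-benzofuran-3-yl 3-methylbutanoate (CNP0252902.1) | C=C(C=O)[C@H]1Oc2ccc([C@H](C)OC(C)=O)cc2[C@H]1OC(=O)CC(C)C | target

**Step count**
Total steps: 13. Longest linear sequence: 13 steps (1 to 19).

**Steps most likely to fail**

1. Step 8 (proposed new method). The copper boryl may add to the aldehyde instead of the allene, residual alkoxide may trigger a carbanion cyclisation of the allenyl ether, or enantiofacial control may be poor and give the (2S,3S)-cis diastereomer. The fallback uses known chemistry, leaves the route at 7 and returns at 19.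
 - 7 is acetylated (Ac2O, pyridine, DMAP) to (1S)-1-[3-(dimethoxymethyl)-4-(prop-2-yn-1-yloxy)phenyl]ethyl acetate F1.
 - Markovnikov hydration of the terminal alkyne (AuCl(PPh3)/AgOTf cat., dioxane/H2O) gives (1S)-1-[3-(dimethoxymethyl)-4-(2-oxopropoxy)phenyl]ethyl acetate F2.
 - PPTS in wet acetone frees (1S)-1-[3-formyl-4-(2-oxopropoxy)phenyl]ethyl acetate F3.
 - Proline (30 mol%, DMF, rt; the antipode that gives the wanted series) effects the known 5-enolexo aldolisation of 2-(2-oxopropoxy)benzaldehydes to the cis ketol (1S)-1-[(2S,3R)-2-acetyl-3-hydroxy-2,3-dihydro-1-benzofuran-5-yl]ethyl acetate F4. C2 is S here only because the acetyl carbon outranks C3.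
 - Non-basic Takai–Lombardo methylenation (Zn, CH2Br2, TiCl4, THF/CH2Cl2) gives (1S)-1-[(2R,3R)-3-hydroxy-2-(prop-1-en-2-yl)-2,3-dihydro-1-benzofuran-5-yl]ethyl acetate F5.
 - Acylation with 15 (pyridine, DMAP) gives (2R,3R)-5-[(1S)-1-acetoxyethyl]-2-(prop-1-en-2-yl)-2,3-dihydro-1-benzofuran-3-yl 3-methylbutanoate F6.
 - Allylic oxidation of the isopropenyl methyl group (SeO2 cat., t-BuOOH, CH2Cl2) gives 19; MnO2 takes on any allylic alcohol, which is the compound F7 of the next fallback.

2. Step 13. Tin hydride may reduce the vinylpalladium before CO insertion (hydrodeiodination), or reduce the new enal in conjugate fashion. The fallback leaves at 18 and returns at 19: Stille coupling of 18 with (tributylstannyl)methanol (Pd(PPh3)4, dioxane, 80 °C) introduces the carbon at the alcohol oxidation level and gives (2R,3R)-5-[(1S)-1-acetoxyethyl]-2-(3-hydroxyprop-1-en-2-yl)-2,3-dihydro-1-benzofuran-3-yl 3-methylbutanoate F7, which MnO2 (CH2Cl2, rt) oxidises to 19.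

3. Step 9. Ate-complex formation at the hindered pinacol boronate may be slow, so that protodeboronation or iodination of the electron-rich ring takes over. The fallback leaves at 13 and returns at 14: KHF2 (MeOH/H2O, rt) converts 13 into potassium {1-[(2R,3R)-5-[(1S)-1-(tert-butyldimethylsilyloxy)ethyl]-3-hydroxy-2,3-dihydro-1-benzofuran-2-yl]ethenyl}trifluoroborate F8, which undergoes the known iodination of organotrifluoroborates with NaI and chloramine-T (THF/H2O, rt) to give 14.

**Further compounds**
F1 | step 8 | (1S)-1-[3-(dimethoxymethyl)-4-(prop-2-yn-1-yloxy)phenyl]ethyl acetate | C[C@H](OC(C)=O)c1ccc(OCC#C)c(C(OC)OC)c1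
F2 | step 8 | (1S)-1-[3-(dimethoxymethyl)-4-(2-oxopropoxy)phenyl]ethyl acetate | C[C@H](OC(C)=O)c1ccc(OCC(C)=O)c(C(OC)OC)c1
F3 | step 8 | (1S)-1-[3-formyl-4-(2-oxopropoxy)phenyl]ethyl acetate | C[C@H](OC(C)=O)c1ccc(OCC(C)=O)c(C=O)c1
F4 | step 8 | (1S)-1-[(2S,3R)-2-acetyl-3-hydroxy-2,3-dihydro-1-benzofuran-5-yl]ethyl acetate | CC(=O)[C@H]1Oc2ccc([C@H](C)OC(C)=O)cc2[C@H]1O
F5 | step 8 | (1S)-1-[(2R,3R)-3-hydroxy-2-(prop-1-en-2-yl)-2,3-dihydro-1-benzofuran-5-yl]ethyl acetate | C=C(C)[C@H]1Oc2ccc([C@H](C)OC(C)=O)cc2[C@H]1O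
F6 | step 8 | (2R,3R)-5-[(1S)-1-acetoxyethyl]-2-(prop-1-en-2-yl)-2,3-dihydro-1-benzofuran-3-yl 3-methylbutanoate | C=C(C)[C@H]1Oc2ccc([C@H](C)OC(C)=O)cc2[C@H]1OC(=O)CC(C)C
F7 | step 13 | (2R,3R)-5-[(1S)-1-acetoxyethyl]-2-(3-hydroxyprop-1-en-2-yl)-2,3-dihydro-1-benzofuran-3-yl 3-methylbutanoate | C=C(CO)[C@H]1Oc2ccc([C@H](C)OC(C)=O)cc2[C@H]1OC(=O)CC(C)C
F8 | step 9 | potassium {1-[(2R,3R)-5-[(1S)-1-(tert-butyldimethylsilyloxy)ethyl]-3-hydroxy-2,3-dihydro-1-benzofuran-2-yl]ethenyl}trifluoroborate | C=C([B-](F)(F)F)[C@H]1Oc2ccc([C@H](C)O[Si](C)(C)C(C)(C)C)cc2[C@H]1O.[K+]
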